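**Retrosynthetic overview**
- Target flavone ⇒ racemic flavanone with a 2-hydroxy-3,4-dimethoxyphenyl B ring. The C5'–O bond (para to the 2'-OH) and the C2=C3 double bond are made in one operation: phenol → p-quinone oxidation, then transfer of the C2/C3 hydrogens to the quinone oxygens.
- Flavanone ⇒ 2',6'-dihydroxychalcone by 6-endo oxa-Michael closure (O1–C2 bond).
- Chalcone ⇒ 2',6'-dihydroxy-4'-methoxyacetophenone + 2-hydroxy-3,4-dimethoxybenzaldehyde (Claisen–Schmidt).
- Ring order: both benzene rings are bought; the pyranone ring is the only ring made (step 2) and is raised to the γ-pyrone level in step 3.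

Assumption: the target SMILES has no stereocentre and no stereogenic double bond, so the compound is achiral and racemic intermediates suffice; both building blocks are taken as catalogue compounds.

**Step 1**
Reactants: 1 1-(2,6-dihydroxy-4-methoxyphenyl)ethan-1-one; 2 2-hydroxy-3,4-dimethoxybenzaldehyde
Product: 3 (E)-1-(2,6-dihydroxy-4-methoxyphenyl)-3-(2-hydroxy-3,4-dimethoxyphenyl)prop-2-en-1-one
Conditions: KOH (50% aq, 10 equiv), EtOH, N2, rt, 48 h; AcOH to pH 5, 0 °C
Reagents that add atoms: none
Why: Claisen–Schmidt (crossed aldol) condensation in which the methyl-ketone enolate of 1 adds to the non-enolisable aldehyde 2 and E1cB loss of water gives the thermodynamically favoured E-enone, the phenols being carried as phenoxides.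

**Step 2**
Reactants: 3 (E)-1-(2,6-dihydroxy-4-methoxyphenyl)-3-(2-hydroxy-3,4-dimethoxyphenyl)prop-2-en-1-one
Product: 4 (±)-5-hydroxy-2-(2-hydroxy-3,4-dimethoxyphenyl)-7-methoxy-2,3-dihydro-4H-chromen-4-one
Conditions: NaOAc (0.5 equiv), EtOH/H2O (4:1), reflux, N2, dark, 12 h
Reagents that add atoms: none
Why: Intramolecular 6-endo-trig oxa-Michael addition (chalcone–flavanone isomerisation) of an A-ring phenol to the enone β-carbon forms the O1–C2 bond and the pyranone ring; the two A-ring OH groups are equivalent, so one product results, and the new C2 stereocentre is formed as a racemate on purpose because step 3 removes it.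

**Step 3**
Reactants: 4 (±)-5-hydroxy-2-(2-hydroxy-3,4-dimethoxyphenyl)-7-methoxy-2,3-dihydro-4H-chromen-4-one
Product: 6 2-(2,5-dihydroxy-3,4-dimethoxyphenyl)-5-hydroxy-7-methoxy-4H-chromen-4-one, via quinonyl flavanone 5 (not isolated)
Conditions: (KSO3)2NO (2.1 equiv), 0.1 M aq KH2PO4/acetone, 0 °C → rt, 1 h; EtOAc extraction, swap to degassed MeCN; i-Pr2NEt (0.2 equiv), Ar, 40 °C, 3 h
Reagents that add atoms: potassium nitrosodisulfonate (Fremy's salt), [O-]S(=O)(=O)N([O])S(=O)(=O)[O-].[K+].[K+]
Why: Proposed new method: phenol-triggered oxygenative desaturation, in which Fremy's radical abstracts the O–H of the only electron-rich, non-chelated phenol (2'-OH; the 5-OH is hydrogen-bonded to C4=O on an acyl-deactivated ring) and a second equivalent couples at the free para carbon C5' to give p-quinone 5 (forming the C5'–O bond), after which catalytic hindered amine removes first the C2–H (vinylogous to the quinone C5'=O through C1'=C6' and further acidified by O1) and then the C3–H α to C4=O, so both hydrogens end on the quinone oxygens, ring B re-aromatises as the 2',5'-hydroquinone and C2=C3 is created in a redox-neutral isomerisation driven by B-ring aromatisation and γ-pyrone conjugation, erasing the C2 stereocentre; closest known reaction types are the Teuber phenol-to-p-quinone oxidation, the base-induced tautomerisation of alkylquinones to quinone methides (ubiquinone → ubichromenol) and the intermolecular quinone (DDQ) dehydrogenation of flavanones.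

**Compound list**
1 | 1-(2,6-dihydroxy-4-methoxyphenyl)ethan-1-one | COc1cc(O)c(C(C)=O)c(O)c1 | starting material
2 | 2-hydroxy-3,4-dimethoxybenzaldehyde | COc1ccc(C=O)c(O)c1OC | starting material
3 | (E)-1-(2,6-dihydroxy-4-methoxyphenyl)-3-(2-hydroxy-3,4-dimethoxyphenyl)prop-2-en-1-one | COc1cc(O)c(C(=O)/C=C/c2ccc(OC)c(OC)c2O)c(O)c1 | intermediate
4 | (±)-5-hydroxy-2-(2-hydroxy-3,4-dimethoxyphenyl)-7-methoxy-2,3-dihydro-4H-chromen-4-one (racemate) | COc1cc(O)c2C(=O)CC(c3ccc(OC)c(OC)c3O)Oc2c1 | intermediate
5 | (±)-2-(4,5-dimethoxy-3,6-dioxocyclohexa-1,4-dien-1-yl)-5-hydroxy-7-methoxy-2,3-dihydro-4H-chromen-4-one (racemate, not isolated) | COc1cc(O)c2C(=O)CC(C3=CC(=O)C(OC)=C(OC)C3=O)Oc2c1 | intermediate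
6 | 2-(2,5-dihydroxy-3,4-dimethoxyphenyl)-5-hydroxy-7-methoxy-4H-chromen-4-one | COc1cc(O)c2c(=O)cc(-c3cc(O)c(OC)c(OC)c3O)oc2c1 | target

**Totals**
Total step count: 3. Longest linear sequence: 3.

**Steps most likely to fail**

Step 3 (the proposed new step). Fremy's salt could attack ring A. The base-triggered hydrogen shift could be slow or diverted by retro-oxa-Michael opening or by addition to the methoxyquinone. The hydroquinone product could be over-oxidised if any oxidant remains. The fallback uses known chemistry, sets out from 4 and comes back at 6. Only the Teuber oxidation is run and quinone 5 is isolated. Compound 5 is reduced with aqueous Na2S2O4 (EtOAc/H2O, rt) to (±)-2-(2,5-dihydroxy-3,4-dimethoxyphenyl)-5-hydroxy-7-methoxy-2,3-dihydro-4H-chromen-4-one F1. F1 is then dehydrogenated with catalytic I2 in DMSO at 120 °C under Ar (standard flavanone-to-flavone dehydrogenation, DMSO as terminal oxidant), with a dithionite work-up to return any quinone, giving 6.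

Step 1. The ketone must form an enolate on top of two phenoxides, and the aldehyde is deactivated as its ortho-phenoxide, so conversion may be poor. The fallback masks the aldehyde phenol and sets out from 2 (with 1 as partner) and comes back at 4. Compound 2 is benzylated (BnBr, K2CO3, DMF, 60 °C) to 2-(benzyloxy)-3,4-dimethoxybenzaldehyde F2. F2 is condensed with 1 (KOH, EtOH, rt) to (E)-3-[2-(benzyloxy)-3,4-dimethoxyphenyl]-1-(2,6-dihydroxy-4-methoxyphenyl)prop-2-en-1-one F3. F3 is cyclised (NaOAc, EtOH, reflux) to (±)-2-[2-(benzyloxy)-3,4-dimethoxyphenyl]-5-hydroxy-7-methoxy-2,3-dihydro-4H-chromen-4-one F4. Hydrogenolysis of F4 (H2 1 atm, Pd/C, EtOAc, rt) gives 4.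

Step 2. The electron-rich B ring lowers the electrophilicity of the β-carbon, so the chalcone–flavanone equilibrium may stop short. The B-ring ortho-OH can also close onto the carbonyl after E/Z isomerisation (chromenol/flavylium manifold). The fallback bypasses the flavanone, sets out from 3 and comes back at 6. Compound 3 undergoes oxidative cyclisation with catalytic I2 in DMSO at 120 °C to 5-hydroxy-2-(2-hydroxy-3,4-dimethoxyphenyl)-7-methoxy-4H-chromen-4-one F5. Teuber oxidation of the B-ring phenol of F5 (Fremy's salt, aq KH2PO4/acetone) gives 2-(4,5-dimethoxy-3,6-dioxocyclohexa-1,4-dien-1-yl)-5-hydroxy-7-methoxy-4H-chromen-4-one F6. Reduction of F6 with aqueous Na2S2O4 gives 6.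

**Further compounds**
F1 | step 3 | (±)-2-(2,5-dihydroxy-3,4-dimethoxyphenyl)-5-hydroxy-7-methoxy-2,3-dihydro-4H-chromen-4-one | COc1cc(O)c2C(=O)CC(c3cc(O)c(OC)c(OC)c3O)Oc2c1
F2 | step 1 | 2-(benzyloxy)-3,4-dimethoxybenzaldehyde | COc1ccc(C=O)c(OCc2ccccc2)c1OC
F3 | step 1 | (E)-3-[2-(benzyloxy)-3,4-dimethoxyphenyl]-1-(2,6-dihydroxy-4-methoxyphenyl)prop-2-en-1-one | COc1cc(O)c(C(=O)/C=C/c2ccc(OC)c(OC)c2OCc3ccccc3)c(O)c1
F4 | step 1 | (±)-2-[2-(benzyloxy)-3,4-dimethoxyphenyl]-5-hydroxy-7-methoxy-2,3-dihydro-4H-chromen-4-one | COc1cc(O)c2C(=O)CC(c3ccc(OC)c(OC)c3OCc4ccccc4)Oc2c1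
F5 | step 2 | 5-hydroxy-2-(2-hydroxy-3,4-dimethoxyphenyl)-7-methoxy-4H-chromen-4-one | COc1cc(O)c2c(=O)cc(-c3ccc(OC)c(OC)c3O)oc2c1
F6 | step 2 | 2-(4,5-dimethoxy-3,6-dioxocyclohexa-1,4-dien-1-yl)-5-hydroxy-7-methoxy-4H-chromen-4-one | COc1cc(O)c2c(=O)cc(C3=CC(=O)C(OC)=C(OC)C3=O)oc2c1
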